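**Numbering convention.** In the discussion the ring is numbered O1, C2 (arylethyl arm), C3, C4 (OH), C5, C6 (aryl). Systematic names in the compound list follow their own locants.

## Analysis of the target

Target 16 is a 1,7-diarylheptanoid whose chain is tied into a single tetrahydropyran ring. C2 carries a 2-(4-hydroxy-3-methoxyphenyl)ethyl arm, C4 a free secondary hydroxyl and C6 a 4-hydroxy-3-methoxyphenyl ring bound directly. The three stereocentres are C2 (S), C4 (R) and C6 (S). Read from the SMILES, all three substituents lie on one face, so the chair carries them all equatorially and 16 is the thermodynamically preferred diastereomer. Unfolded, the C2–O1 and C4–OH bonds form a 1,3-anti pair of carbinol centres. The sensitive groups are the two guaiacol phenols (acidic, easily oxidised) and the C6–O1 bond, a benzylic ether activated by a para oxygen that can ionise under acid and is exposed to hydrogenolysis. The difficulty is absolute control of two remote carbinol centres in a flexible chain in few steps, with C6 then set relative to them and the electron-rich arenes left intact. The strategy rests on the fact that C2 and C4 are each flanked by CH2 groups (the arm CH2 and C3; C3 and C5). That is the pattern left when both CH2 termini of the C2-symmetric diepoxide 3 are opened by carbon nucleophiles, and C6 sits at the ketone oxidation level of an acyl anion.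

## Retrosynthetic reasoning

**16 to 15.** Both phenols are masked as benzyl ethers. These survive organolithium, organomagnesium and silyl triflate chemistry and fall together in one final hydrogenolysis. No skeletal bond is cut.

**15 to 12.** The O1–C6 ring bond and the C6–H bond are cut, giving the open-chain dihydroxy ketone 12. C6 is chosen because it is the one stereocentre that is both benzylic and bound to the ring oxygen, so it can pass through an sp2 state. In the forward direction 12 closes to hemiketal 13, ionises to oxocarbenium ion 14 and takes hydride axially. C6 therefore does not have to be carried through the synthesis, and the isomer formed is also the thermodynamic one.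

**12 to 11.** The aryl ketone is traced to its dithiane. C6 must have been a nucleophile when C5–C6 was made, and the dithiane is the acyl anion equivalent that allows this.

**11 to 5, 3 and 8 (through 9 and 10).** Two C–C bonds are cut: C5–C6 and the bond between the two CH2 groups of the arm. Each cut lies at a CH2 next to a carbinol carbon, the retron of terminal epoxide opening. Both epoxides belong to one molecule, 3, whose ends are homotopic. The gain is a three-fragment convergence in which both stereocentres come unchanged from 3. The forward reaction must open 3 once with 9 to give 10 and then open the remaining epoxide with 8.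

**3 to 2 to 1.** The epoxide C–O bonds go back to the bis-chlorohydrin 2, and its two carbinol C–H bonds to the diketone 1. One double asymmetric hydrogenation sets both centres. A mis-set centre ends up mainly in the meso diol, which is discarded, so the enantiopurity of 2 is amplified.

**5 from 4; 8 from 7 from 6.** These are functional group changes only: thioacetalisation of aldehyde 4, and chlorination of alcohol 6 followed by magnesium insertion.

## Alternatives that were turned down

**Alternative 1:** The O1–C2 bond is disconnected, so that the all-cis styryl pyran A1 comes from the acyclic allylic alcohol A2. In the forward step Re2O7 forms a perrhenate ester of A2, transposes it and ionises it to a cinnamyl cation. The C6 hydroxyl traps this cation reversibly until the all-equatorial A1 accumulates.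

- For: neither the position nor the configuration of the allylic hydroxyl matters and C2 corrects itself. On the setting of C2 this is stronger than the chosen route.
- Against: A2 still needs C4 and C6 as a defined anti-1,3 pair with the C4 oxygen differentiated, which means separate stereocontrolled operations and a protection in a linear chain.
- Against: the C6 hydroxyl of A2 is itself a para-alkoxybenzylic alcohol that Re2O7 can ionise, opening elimination to a styrene and Friedel–Crafts alkylation of the guaiacyl rings.
- Against: A1 keeps a styryl alkene that must be hydrogenated while C2–O1 is allylic and C6–O1 benzylic, so two ring C–O bonds are exposed to hydrogenolysis.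
- Comparison: the chosen route delivers C2 and C4 from one catalytic asymmetric step, has the arm saturated from the start, and leaves only one activated C–O bond for the final step.

**Alternative 2:** Three bonds are disconnected (C2–C3, C5–C6, O1–C6), leading to the pyranone ester A3 from propanal A4, bis-silyl dienolate A5 and aldehyde 4. In the forward step a Ti(OiPr)4–BINOL-catalysed vinylogous Mukaiyama aldol of A5 with A4 sets C2. TiCl4 then drives Knoevenagel condensation with 4 and oxa-Michael closure in the same flask.

- For: the whole ring is assembled in one flask from simple aldehydes and 2,6-cis follows from reversible conjugate addition. On step economy of ring construction this is stronger than the chosen route.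
- Against: A3 carries an ester that must be excised (giving ketone A6) and a C4 ketone that must be reduced, which is a further diastereoselection even if small hydrides favour the required equatorial alcohol.
- Against: the only source of absolute configuration is a catalytic aldol on an enolisable unbranched aldehyde, where enantioselectivity is less dependable than with aromatic aldehydes.
- Against: 4 is an electron-rich and therefore sluggish Knoevenagel partner.
- Comparison: the chosen route offers enantiopurity secured by a double hydrogenation with built-in amplification and a crystalline intermediate, a C4 hydroxyl that is correct from the start, and no redox adjustment of the ring.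

**Alternative 3:** The C2–C3 bond is disconnected, taking pyranone A6 back to the cis enol acetal A7, which is made from hydroxy acid A8 and propanal A4. In the forward step Me2AlCl ionises the acetal C–O bond of A7 to an oxocarbenium ion and an aluminium enolate. These recombine through carbon in a chair to give 2,6-cis A6 (Petasis–Ferrier rearrangement).

- For: the 2,6-cis outcome is very dependable, probably more so than hydride delivery to 14, and one stereocentre (in A8) controls everything.
- Against: the sequence is long and linear. It needs A8, acetalisation to the cis dioxanone, carbonyl methylenation with stoichiometric Cp2TiMe2, the rearrangement, ketone reduction and deprotection.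
- Against: A7 contains an electron-rich benzylic C6–O bond during a strongly Lewis acidic step, so ionisation at C6 competes with the intended acetal ionisation.
- Against: C4 is again set late by reduction.
- Comparison: the chosen route is shorter and convergent and installs C2 and C4 together.

Key step: step 6

Assumption: 1, 4 and 6 are taken as purchasable. The (S)-BINAP ligand in step 1 is assigned by analogy with the facial sense of RuCl2(BINAP) hydrogenation of 4-chloro-3-oxobutanoates; if the sign of rotation of 3 shows the opposite series, the (R)-ligand is used.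

## Route

Step 1
Reactants: 1 1,5-dichloropentane-2,4-dione
Product: 2 (2R,4R)-1,5-dichloropentane-2,4-diol
Conditions: H2 (85 atm), [RuCl2((S)-BINAP)]2·NEt3 (0.2 mol%), MeOH, 100 °C; recrystallise
Reagents that add atoms: none
Why: Noyori asymmetric hydrogenation of a 1,3-diketone; each carbonyl is reduced on the chelated divalent ruthenium–BINAP hydride with ligand-controlled facial selectivity, giving the anti diol, and a mis-set centre falls mainly into the meso diol, which crystallisation should remove.

Step 2
Reactants: 2 (2R,4R)-1,5-dichloropentane-2,4-diol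
Product: 3 (2R,4R)-1,2:4,5-diepoxypentane
Conditions: KOH (powdered), Et2O, rt; distil
Reagents that add atoms: none
Why: Double intramolecular Williamson closure (3-exo-tet SN2 at the CH2Cl carbons); the carbinol C–O bonds are not touched, so both configurations are retained.

Step 3
Reactants: 4 4-(benzyloxy)-3-methoxybenzaldehyde
Product: 5 2-[4-(benzyloxy)-3-methoxyphenyl]-1,3-dithiane
Conditions: HS(CH2)3SH (1.1 equiv), BF3·OEt2 (0.2 equiv), CH2Cl2, 0 °C to rt
Reagents that add atoms: propane-1,3-dithiol, SCCCS
Why: Lewis acid-catalysed dithioacetalisation of an aromatic aldehyde; the aryl benzyl ether is inert to catalytic BF3·OEt2 at this temperature.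

Step 4
Reactants: 6 [4-(benzyloxy)-3-methoxyphenyl]methanol
Product: 7 1-(benzyloxy)-4-(chloromethyl)-2-methoxybenzene
Conditions: SOCl2 (1.2 equiv), CH2Cl2, 0 °C; evaporate, use at once
Reagents that add atoms: thionyl chloride, O=S(Cl)Cl
Why: Chlorodehydroxylation through the chlorosulfite ester, fast for an electron-rich benzylic alcohol; the chloride is used fresh because it self-alkylates on storage.

Step 5
Reactants: 7 1-(benzyloxy)-4-(chloromethyl)-2-methoxybenzene
Product: 8 [4-(benzyloxy)-3-methoxybenzyl]magnesium chloride (THF solution, titrated)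
Conditions: Mg turnings (3 equiv, I2-activated), THF, 0 °C, slow addition of dilute 7
Reagents that add atoms: magnesium, [Mg]
Why: Grignard formation by insertion of magnesium metal into the benzylic C–Cl bond; slow addition of dilute halide to excess metal keeps the halide concentration low and so limits Wurtz coupling.

Step 6
Reactants: 5 2-[4-(benzyloxy)-3-methoxyphenyl]-1,3-dithiane; 3 (2R,4R)-1,2:4,5-diepoxypentane; 8 [4-(benzyloxy)-3-methoxybenzyl]magnesium chloride
Product: 11 (2R,4S)-1-{2-[4-(benzyloxy)-3-methoxyphenyl]-1,3-dithian-2-yl}-6-[4-(benzyloxy)-3-methoxyphenyl]hexane-2,4-diol, via lithiated dithiane 9 (not isolated), via lithium epoxy alkoxide 10 (not isolated)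
Conditions: 5, n-BuLi (1.05 equiv), THF, −78 to −20 °C; add dropwise to 3 (1.2 equiv), THF, −25 °C; then CuI (15 mol%), 8 (3 equiv), −40 to 0 °C; aq. NH4Cl
Reagents that add atoms: none
Why: n-BuLi removes the C2–H of 5, acidified by two sulfurs and the aryl ring, to give the aroyl anion equivalent 9. Added slowly to a slight excess of 3, 9 attacks one terminal epoxide CH2 by SN2; the two epoxides are exchanged by the C2 axis, so either choice gives the same alkoxide 10 and only mono- versus bis-opening needs control, which inverse addition and stoichiometry provide. The lithium alkoxide of 10 does not consume the second nucleophile and can reach the remaining epoxide only through disfavoured oxetane or 5-endo closures. CuI and 8 then form a benzylcopper species that opens the second epoxide, again at its CH2 terminus. The closest known reaction type is the sequential opening of C2-symmetric 1,2:4,5-diepoxypentane by a 2-lithio-1,3-dithiane and then an organocopper reagent. No ring is closed and no stereocentre is created: only CH2–O bonds break, so both carbinol configurations of 3 pass into 11 as the 1,3-anti diol (the 4S descriptor reflects a priority change, not an inversion). The selectivities needed are terminal over internal attack, secured by the steric preference of SN2 opening of monosubstituted epoxides, and one addition of 9 per molecule of 3.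

Step 7
Reactants: 11 (2R,4S)-1-{2-[4-(benzyloxy)-3-methoxyphenyl]-1,3-dithian-2-yl}-6-[4-(benzyloxy)-3-methoxyphenyl]hexane-2,4-diol
Product: 12 (3R,5S)-1,7-bis[4-(benzyloxy)-3-methoxyphenyl]-3,5-dihydroxyheptan-1-one
Conditions: MeI (10 equiv), CaCO3 (5 equiv), MeCN–H2O (9:1), 40 °C
Reagents that add atoms: water, O
Why: Alkylative hydrolysis of a dithioketal: S-methylation, ring opening to a thionium ion stabilised by the para-alkoxyaryl group, and capture by water; the method is non-oxidative, so the electron-rich arenes are spared, and CaCO3 buffers the HI so the β-hydroxy ketone should neither dehydrate nor undergo retro-aldol cleavage (12 may equilibrate with hemiketal 13).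

Step 8
Reactants: 12 (3R,5S)-1,7-bis[4-(benzyloxy)-3-methoxyphenyl]-3,5-dihydroxyheptan-1-one
Product: 15 (2S,4R,6S)-2-[4-(benzyloxy)-3-methoxyphenyl]-6-{2-[4-(benzyloxy)-3-methoxyphenyl]ethyl}oxan-4-ol, via cyclic hemiketal 13 (not isolated), via oxocarbenium ion 14 (not isolated)
Conditions: Et3SiH (5 equiv), TMSOTf (2 equiv), CH2Cl2, −78 to −40 °C; aq. NaHCO3; then K2CO3, MeOH, rt
Reagents that add atoms: none
Why: Reductive etherification (ionic hydrogenation of a hemiketal): the δ-hydroxyl closes onto the ketone to give 13, TMSOTf ionises it to the aryl-stabilised six-membered oxocarbenium ion 14, and Et3SiH adds axially to the half-chair that holds the C2 arm and the C4 oxygen pseudo-equatorial, so the new C6–H is axial and the aryl group equatorial (2,4,6-all-cis, also the thermodynamic isomer). Any transient O-silylation at C4 is reversed by the methanolic K2CO3 work-up.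

Step 9
Reactants: 15 (2S,4R,6S)-2-[4-(benzyloxy)-3-methoxyphenyl]-6-{2-[4-(benzyloxy)-3-methoxyphenyl]ethyl}oxan-4-ol
Product: 16 (2S,4R,6S)-2-(4-hydroxy-3-methoxyphenyl)-6-[2-(4-hydroxy-3-methoxyphenyl)ethyl]oxan-4-ol
Conditions: H2 (1 atm), Pd/C (10% Pd on carbon), EtOAc, rt; stop at full conversion
Reagents that add atoms: none
Why: Catalytic hydrogenolysis of aryl benzyl ethers, which are primary benzylic C–O bonds with a phenoxide-type leaving group and should cleave faster than the secondary cyclic benzylic ether C6–O1 in neutral, acid-free solvent; no stereocentre is touched.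

## Compound list

1 | 1,5-dichloropentane-2,4-dione | O=C(CCl)CC(=O)CCl | starting material
2 | (2R,4R)-1,5-dichloropentane-2,4-diol | ClC[C@H](O)C[C@@H](O)CCl | intermediate
3 | (2R,4R)-1,2:4,5-diepoxypentane | C1[C@H](O1)C[C@@H]1CO1 | intermediate
4 | 4-(benzyloxy)-3-methoxybenzaldehyde | COc1cc(C=O)ccc1OCc1ccccc1 | starting material
5 | 2-[4-(benzyloxy)-3-methoxyphenyl]-1,3-dithiane | COc1cc(C2SCCCS2)ccc1OCc1ccccc1 | intermediate
6 | [4-(benzyloxy)-3-methoxyphenyl]methanol | COc1cc(CO)ccc1OCc1ccccc1 | starting material
7 | 1-(benzyloxy)-4-(chloromethyl)-2-methoxybenzene | COc1cc(CCl)ccc1OCc1ccccc1 | intermediate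
8 | [4-(benzyloxy)-3-methoxybenzyl]magnesium chloride | COc1cc(C[Mg]Cl)ccc1OCc1ccccc1 | intermediate
9 | 2-lithio-2-[4-(benzyloxy)-3-methoxyphenyl]-1,3-dithiane | COc1cc(C2([Li])SCCCS2)ccc1OCc1ccccc1 | intermediate (not isolated)
10 | lithium (2R)-1-{2-[4-(benzyloxy)-3-methoxyphenyl]-1,3-dithian-2-yl}-3-[(2R)-oxiran-2-yl]propan-2-olate | C1[C@H](O1)C[C@@H](O[Li])CC2(c3ccc(OCc4ccccc4)c(OC)c3)SCCCS2 | intermediate (not isolated)
11 | (2R,4S)-1-{2-[4-(benzyloxy)-3-methoxyphenyl]-1,3-dithian-2-yl}-6-[4-(benzyloxy)-3-methoxyphenyl]hexane-2,4-diol | COc1cc(CC[C@H](O)C[C@@H](O)CC2(c3ccc(OCc4ccccc4)c(OC)c3)SCCCS2)ccc1OCc1ccccc1 | intermediate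
12 | (3R,5S)-1,7-bis[4-(benzyloxy)-3-methoxyphenyl]-3,5-dihydroxyheptan-1-one | COc1cc(CC[C@H](O)C[C@@H](O)CC(=O)c2ccc(OCc3ccccc3)c(OC)c2)ccc1OCc1ccccc1 | intermediate
13 | (4R,6S)-2-[4-(benzyloxy)-3-methoxyphenyl]-6-{2-[4-(benzyloxy)-3-methoxyphenyl]ethyl}oxane-2,4-diol (C2 epimers) | COc1cc(CC[C@H]2C[C@@H](O)CC(O)(c3ccc(OCc4ccccc4)c(OC)c3)O2)ccc1OCc1ccccc1 | intermediate (not isolated)
14 | (2S,4R)-6-[4-(benzyloxy)-3-methoxyphenyl]-2-{2-[4-(benzyloxy)-3-methoxyphenyl]ethyl}-4-hydroxy-3,4-dihydro-2H-pyran-1-ium trifluoromethanesulfonate | COc1cc(CC[C@H]2C[C@@H](O)CC(c3ccc(OCc4ccccc4)c(OC)c3)=[O+]2)ccc1OCc1ccccc1.[O-]S(=O)(=O)C(F)(F)F | intermediate (not isolated)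
15 | (2S,4R,6S)-2-[4-(benzyloxy)-3-methoxyphenyl]-6-{2-[4-(benzyloxy)-3-methoxyphenyl]ethyl}oxan-4-ol | COc1cc(CC[C@H]2C[C@@H](O)C[C@@H](c3ccc(OCc4ccccc4)c(OC)c3)O2)ccc1OCc1ccccc1 | intermediate
16 | (2S,4R,6S)-2-(4-hydroxy-3-methoxyphenyl)-6-[2-(4-hydroxy-3-methoxyphenyl)ethyl]oxan-4-ol | COc1cc(CC[C@H]2C[C@@H](O)C[C@@H](c3ccc(O)c(OC)c3)O2)ccc1O | target

## Step count and least certain steps

Total: 9 steps. Longest linear sequence: 6 steps (1 to 2 to 3 to 11 to 12 to 15 to 16; the branch 6 to 7 to 8 to 11 onward is equally long).

**Step 6 (key step).**
- Risk: loss of mono-selectivity in the first opening, because a second molecule of 9 can add to the epoxide of 10. In the second stage the CuI-catalysed opening may be slow in the presence of the lithium alkoxide and the thioacetal sulfurs, which leaves room for chloride opening of the epoxide through the Schlenk equilibrium.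
- Fallback: set out from 5, 3 and 7 and rejoin at 11, with the two openings run separately and the organomagnesium replaced by a sulfone-stabilised benzyl anion. Lithiated 5 is added to a larger excess of 3 (the excess is recovered by distillation) and quenched to isolate the epoxy alcohol (2R)-1-{2-[4-(benzyloxy)-3-methoxyphenyl]-1,3-dithian-2-yl}-3-[(2R)-oxiran-2-yl]propan-2-ol F1. Chloride 7 and PhSO2Na in DMF give 1-(benzyloxy)-2-methoxy-4-[(phenylsulfonyl)methyl]benzene F2. F2 is deprotonated with n-BuLi (2.2 equiv of anion; the first equivalent deprotonates the hydroxyl of F1) in THF–DMPU at −78 °C to rt. It opens the epoxide of F1 at the CH2 terminus to give (2R,4R)-1-{2-[4-(benzyloxy)-3-methoxyphenyl]-1,3-dithian-2-yl}-6-[4-(benzyloxy)-3-methoxyphenyl]-6-(phenylsulfonyl)hexane-2,4-diol F3 as both C6 epimers. Reductive desulfonylation (Na(Hg), Na2HPO4, MeOH, −20 °C) removes the sulfonyl group and gives 11.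

**Step 8.**
- Risk: over-reduction. The new C6–O1 bond is a para-alkoxybenzylic ether and can re-ionise under TMSOTf, after which a second hydride transfer opens the ring. Acid-promoted β-elimination of the C4 oxygen from the open keto form may also compete before hemiketalisation.
- Fallback: set out from 12 and rejoin at 15 by cyclodehydration under thermodynamic control. NaBH4 in MeOH at 0 °C reduces the ketone to (3R,5S)-1,7-bis[4-(benzyloxy)-3-methoxyphenyl]heptane-1,3,5-triol F4 (both C1 epimers; no selectivity is needed). Catalytic p-TsOH in CH2Cl2 at rt then ionises the benzylic alcohol reversibly, and the C5 hydroxyl closes the ring to the all-equatorial 15 without any hydride donor present.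

**Step 5.**
- Risk: Wurtz-type homocoupling of the electron-rich benzylic chloride with freshly formed organomagnesium, which lowers the titre and contaminates step 6 with the bibenzyl.
- Fallback: set out from 7 and rejoin at 11 through a halide-free benzyl anion. Bu3SnLi (from Bu3SnH and LDA) in THF at −78 °C displaces chloride to give tributyl{[4-(benzyloxy)-3-methoxyphenyl]methyl}stannane F5. Tin–lithium exchange with n-BuLi (THF, −78 °C) gives {[4-(benzyloxy)-3-methoxyphenyl]methyl}lithium F6, which is added with CuI (15 mol%) to alkoxide 10 in place of 8 and gives 11.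

**Step 9.**
- Risk: over-hydrogenolysis, that is, cleavage of the benzylic C6–O1 ring bond once the phenols are unmasked and the ring carbon becomes more electron-rich.
- Fallback: set out from 12 and rejoin at 16 by debenzylating before the ring exists. H2 and Pd/C in EtOAc convert 12 into (3R,5S)-3,5-dihydroxy-1,7-bis(4-hydroxy-3-methoxyphenyl)heptan-1-one F7, which has no benzylic C–O bond to lose. Reductive etherification of F7 (Et3SiH, TMSOTf, CH2Cl2–MeCN, −78 °C; then K2CO3, MeOH) then gives 16 directly.

## Further compounds

F1 | step 6 | (2R)-1-{2-[4-(benzyloxy)-3-methoxyphenyl]-1,3-dithian-2-yl}-3-[(2R)-oxiran-2-yl]propan-2-ol | C1[C@H](O1)C[C@@H](O)CC2(c3ccc(OCc4ccccc4)c(OC)c3)SCCCS2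
F2 | step 6 | 1-(benzyloxy)-2-methoxy-4-[(phenylsulfonyl)methyl]benzene | COc1cc(CS(=O)(=O)c2ccccc2)ccc1OCc1ccccc1
F3 | step 6 | (2R,4R)-1-{2-[4-(benzyloxy)-3-methoxyphenyl]-1,3-dithian-2-yl}-6-[4-(benzyloxy)-3-methoxyphenyl]-6-(phenylsulfonyl)hexane-2,4-diol (both C6 epimers) | COc1cc(C(C[C@H](O)C[C@@H](O)CC2(c3ccc(OCc4ccccc4)c(OC)c3)SCCCS2)S(=O)(=O)c2ccccc2)ccc1OCc1ccccc1
F4 | step 8 | (3R,5S)-1,7-bis[4-(benzyloxy)-3-methoxyphenyl]heptane-1,3,5-triol (both C1 epimers) | COc1cc(CC[C@H](O)C[C@@H](O)CC(O)c2ccc(OCc3ccccc3)c(OC)c2)ccc1OCc1ccccc1
F5 | step 5 | tributyl{[4-(benzyloxy)-3-methoxyphenyl]methyl}stannane | COc1cc(C[Sn](CCCC)(CCCC)CCCC)ccc1OCc1ccccc1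
F6 | step 5 | {[4-(benzyloxy)-3-methoxyphenyl]methyl}lithium | COc1cc(C[Li])ccc1OCc1ccccc1
F7 | step 9 | (3R,5S)-3,5-dihydroxy-1,7-bis(4-hydroxy-3-methoxyphenyl)heptan-1-one | COc1cc(CC[C@H](O)C[C@@H](O)CC(=O)c2ccc(O)c(OC)c2)ccc1O
A1 | alternative 1 | 2,4,6-all-cis 4-(benzyloxy)-2-[4-(benzyloxy)-3-methoxyphenyl]-6-[(E)-2-(4-benzyloxy-3-methoxyphenyl)ethenyl]oxane | COc1cc(/C=C/[C@H]2C[C@@H](OCc6ccccc6)C[C@@H](c3ccc(OCc4ccccc4)c(OC)c3)O2)ccc1OCc1ccccc1
A2 | alternative 1 | (E)-5-(benzyloxy)-1,7-bis[4-(benzyloxy)-3-methoxyphenyl]hept-1-ene-3,7-diol, anti C5/C7, C3 configuration free (one of the two interconverting allylic isomers) | COc1cc(/C=C/C(O)C[C@@H](OCc2ccccc2)C[C@H](O)c2ccc(OCc3ccccc3)c(OC)c2)ccc1OCc1ccccc1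
A3 | alternative 2 | methyl 2,6-cis-2-[4-(benzyloxy)-3-methoxyphenyl]-6-{2-[4-(benzyloxy)-3-methoxyphenyl]ethyl}-4-hydroxy-5,6-dihydro-2H-pyran-3-carboxylate (enol form of the β-keto ester) | COc1cc(CC[C@H]2CC(O)=C(C(=O)OC)[C@@H](c3ccc(OCc4ccccc4)c(OC)c3)O2)ccc1OCc1ccccc1
A4 | alternative 2 | 3-[4-(benzyloxy)-3-methoxyphenyl]propanal | COc1cc(CCC=O)ccc1OCc1ccccc1
A5 | alternative 2 | 1-methoxy-1,3-bis(trimethylsilyloxy)buta-1,3-diene | COC(O[Si](C)(C)C)=CC(=C)O[Si](C)(C)C
A6 | alternative 3 | (2S,6S)-2-[4-(benzyloxy)-3-methoxyphenyl]-6-{2-[4-(benzyloxy)-3-methoxyphenyl]ethyl}oxan-4-one | COc1cc(CC[C@H]2CC(=O)C[C@@H](c3ccc(OCc4ccccc4)c(OC)c3)O2)ccc1OCc1ccccc1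
A7 | alternative 3 | 2,6-cis-6-[4-(benzyloxy)-3-methoxyphenyl]-2-{2-[4-(benzyloxy)-3-methoxyphenyl]ethyl}-4-methylidene-1,3-dioxane | C=C1C[C@@H](c2ccc(OCc3ccccc3)c(OC)c2)O[C@@H](CCc2ccc(OCc3ccccc3)c(OC)c2)O1
A8 | alternative 3 | (3S)-3-[4-(benzyloxy)-3-methoxyphenyl]-3-hydroxypropanoic acid | OC(=O)C[C@H](O)c1ccc(OCc2ccccc2)c(OC)c1
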